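# Rubrolide A by oxidative ring expansion of a squarate-derived 4-hydroxycyclobutenone

## Analysis of the target

Rubrolide A is a fully unsaturated γ-lactone, a 2(5H)-furanone with ring atoms O1, carbonyl C2, C3–H, C4 and C5. C4 carries a 3,5-dibromo-4-hydroxyphenyl group. C5 is doubly bonded to the exocyclic carbon C6, which carries a second ring of the same kind. There is no stereocentre. The only stereochemical element is the C5=C6 double bond, which is Z: the benzylidene aryl lies on the side of O1, away from the C4 aryl.

The sensitive parts are the cross-conjugated enol lactone and the two 2,6-dibromophenols. The enol lactone is open to nucleophiles, strong base and light-induced Z/E isomerisation. The phenols are acidic and easily oxidised, and their C–Br bonds rule out organometallic steps once they are present.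

The difficulty is placement rather than size. Hydrogen at C3, aryl at C4, the ylidene at C5 and its geometry must all be set without ambiguity, and four bromine atoms must end up only ortho to the two hydroxyl groups.

The strategy rests on the position of O1 between the carbonyl carbon C2 and the acetal-level carbon C5. Taking O1 out and joining C2 to C5 leaves a four-membered carbocycle C2–C3–C4–C5. This is a cyclobutenone whose carbinol carbon C5 already carries C6 and its aryl group. Such a ring can be assembled from a squaric ester with full regiocontrol, and an oxidative ring expansion then puts O1 back.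

## Retrosynthetic reasoning

**15 ⇒ 14.** The four C–Br bonds are cut first. Aryl bromides flanking a phenol cannot be carried through the magnesium and lithium reagents 5 and 9. The free phenols of 14 direct an electrophile to exactly the four positions needed, since para is occupied. The forward reaction has to brominate each ring twice without touching C3 or the C5=C6 double bond.

**14 ⇒ 13.** The two phenolic O–H bonds are masked as methyl ethers. Methyl is indifferent to every earlier operation: hydride, organomagnesium and organolithium reagents, aqueous acid, a lead oxidant and an amidine base. Its removal by a boron Lewis acid is compatible with the butenolide.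

**13 ⇒ 12.** The C5=C6 double bond is traced back to a single bond by returning a hydrogen to C6 and an acetoxy group to C5. C5 is then an acylal carbon, which is the oxidation level the ring expansion delivers. C6 holds the only β-hydrogens, so the forward elimination can only go exocyclic. The Z geometry is favoured because the E isomer would press the two aryl groups together.

**12 ⇒ 11 (key disconnection).** O1 is taken out from between C2 and C5 and the C2–C5 bond is restored. This gives the cyclobutenone 11, in which C5 is a tertiary carbinol carbon bearing the benzyl group. The cut is made here because every substituent position of the lactone can be fixed beforehand in a carbocycle where regiochemistry is easy to dictate. The heteroatom is inserted last, and only at the one place where a C–C bond flanks the carbinol and the carbonyl. The forward reaction has to break the C2–C5 bond, join the former hydroxyl oxygen to C2 and leave C5 at the acylal level.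

**11 ⇒ 7 + 9.** The C4–aryl bond is cut. In 7 the future C4 is the carbonyl carbon of a vinylogous ester and the future C2 carries an isopropoxy group. 1,2-Addition of the aryllithium 9 (from 8) followed by acid-induced 1,3-transposition moves the carbonyl to C2 and leaves aryl on C4. Only one electrophilic π-system is left in 7, and attack at either of its ends gives the same constitution, so there is no regiochemical choice to be made.

**7 ⇒ 6 ⇒ 3 + 5.** The O–Si bond and then the C5–C6 bond are cut. In the dione 3 the carbonyl conjugated with the isopropoxy group is deactivated as a vinylogous ester. The benzylic Grignard reagent 5 (from 4) is therefore directed to the other carbonyl, which becomes C5. The silyl ether in 7 keeps the next addition at the mono-alkoxide stage.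

**3 ⇒ 1.** The C3–H bond is cut. One isopropoxy group of the commercial squarate 1 is exchanged for hydrogen by hydride addition and acid-induced transposition. The second isopropoxy group is kept through 3, 6 and 7 as the element that controls both carbon–carbon bond formations and then leaves. 1 already contains the complete four-membered ring, so no ring has to be built before the key step.

## Alternatives that were turned down

**Alternative 1: two arylacetylene units and carbon dioxide joined on nickel.**
- Disconnection: the lactone is opened at O1–C5 to the (Z)-enynoic acid A1. A1 is then cut at C2–C3 and C4–C5 into 4-ethynylanisole A2 (used twice), carbon dioxide A3 and the alkynylzinc reagent A4.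
- Forward key step: A2 and A3 couple oxidatively on stoichiometric zerovalent nickel to the nickelalactone A5, forming C2–C3. A4 transmetalates, and reductive elimination at the aryl-bearing carbon forms C4–C5 and gives A1. Lactonisation onto the triple bond would then give 13.
- For it: three components converge in one step, both aryl carbons come from one alkyne, and the metallacycle fixes carboxyl and alkynyl cis. The route would be about half as long as the chosen one, so on step economy it is clearly stronger.
- Against it for this target: the ring size is not secured by the key step. The carboxyl oxygen must attack C5 (5-exo-dig) and not C6 (6-endo-dig). C6 bears the 4-methoxyphenyl donor, where positive character is best stabilised once the alkyne is activated, so the isomeric pyranone A6 is a real competitor. The step also needs a full equivalent of air-sensitive zerovalent nickel.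
- Comparison: the chosen strategy is longer and uses stoichiometric lead. In return O1 can only enter between C2 and C5, so the five-membered ring and all substituent positions are fixed by constitution.

**Alternative 2: biomimetic dimerisation of an arylpyruvate.**
- Disconnection: C4–C5 and O1–C2 are cut between two identical units of methyl 3-(4-methoxyphenyl)-2-oxopropanoate A8.
- Forward key step: under an amidine base the enolate of one molecule of A8 adds to the ketone of the other (C4–C5). The tertiary alkoxide closes onto the ester of the donor (O1–C2) to give the hydroxybutenolide ester A7.
- For it: one cheap building block is used twice, all carbons and both aryl groups are placed in a single step, and the aldol–lactonisation is mechanistically very safe, probably safer than a lead oxidation.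
- Against it for this target: A7 has the wrong oxidation level at two ring carbons. C3 carries a hydroxyl group that must be removed by sulfonylation and reduction. C5 carries an ester that must be excised with formation of the C5=C6 double bond, which needs hydrolysis and an oxidative decarboxylation. These corrections, plus preparation of A8, demethylation and bromination, make the route at least as long as the chosen one.
- Comparison: the chosen key product 12 already has hydrogen at C3 and a leaving group at C5, so one elimination reaches 13. Alternative 2 is stronger in the reliability and cost of its key step.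

**Alternative 3: phosphoranylideneketene annulation of an α-hydroxychalcone.**
- Disconnection: O1–C2 and C3=C4 are cut. The C2–C3 unit comes from (triphenylphosphoranylidene)ketene A11 and the rest from the enolised 1,2-diketone A10, which already carries all four bromine atoms.
- Forward key step: the enol hydroxyl of A10 adds to the ketene carbon of A11 (O1–C2). The resulting ester ylide closes on the aryl ketone by intramolecular Wittig reaction (C3=C4) to give the tetrabromo dimethyl ether A9. One ether cleavage would then give 15.
- For it: the bromine atoms arrive with the aromatic building blocks, so no late halogenation is needed. The exocyclic geometry is pre-set in the hydrogen-bonded Z enol, and the route would be several steps shorter. On halogen placement and step economy it is stronger than the chosen strategy.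
- Against it for this target: ring closure is the least favourable Wittig combination, an ester-stabilised ylide with a conjugated aryl ketone. It needs heating, during which the enol ester may isomerise or A11 may acylate a second time. A10 is in equilibrium with its diketone tautomer, so O-acylation is not the only path. Tetrabrominated intermediates of low solubility are carried from the start.
- Comparison: the chosen strategy forms the heterocycle at room temperature from a precursor in which each bond position is enforced by an alkoxy control group. It pays for this with two protecting-group-related steps and the late bromination.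

Key step: step 5

## Route

Remark: the target has no stereocentre. Compounds 6, 7, 11 and 12 are carried as racemates and 10 as a mixture of diastereomers, since every sp3 stereocentre is erased by step 6.

Step 1
Reactants: 1 diisopropyl squarate (3,4-diisopropoxycyclobut-3-ene-1,2-dione)
Product: 3 3-isopropoxycyclobut-3-ene-1,2-dione, via 4-hydroxy-2,3-diisopropoxycyclobut-2-en-1-one 2 (not isolated)
Conditions: LiAlH(OtBu)3, THF, −78 °C; then conc. HCl, CH2Cl2, rt
Reagents that add atoms: water, O
Why: The bulky hydride adds once to one of the two equivalent vinylogous-ester carbonyls (1,2-reduction) to give 2. Acid ionises the allylic hydroxyl to an alkoxy-stabilised cyclobutenyl cation; aqueous capture at the distal isopropoxy carbon and loss of isopropanol give the dione 3. This reduction–transposition is the standard entry to semisquaric esters.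

Step 2
Reactants: 3 3-isopropoxycyclobut-3-ene-1,2-dione; 4 4-methoxybenzyl chloride
Product: 6 4-hydroxy-3-isopropoxy-4-(4-methoxybenzyl)cyclobut-2-en-1-one (racemic), via 4-methoxybenzylmagnesium chloride 5 (not isolated)
Conditions: Mg, Et2O, 0 °C (4 to 5, slow addition); then 3, THF, −78 °C; sat. aq. NH4Cl
Reagents that add atoms: none
Why: Grignard 1,2-addition. The carbonyl of 3 that is conjugated with the isopropoxy group is a vinylogous ester, so the reagent should attack the ketone carbonyl next to the isopropoxy-bearing carbon, as organometallics do with 3-alkoxycyclobutenediones in general. The new carbinol centre forms as a racemate and needs no control.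

Step 3
Reactants: 6 4-hydroxy-3-isopropoxy-4-(4-methoxybenzyl)cyclobut-2-en-1-one
Product: 7 3-isopropoxy-4-(4-methoxybenzyl)-4-(trimethylsilyloxy)cyclobut-2-en-1-one (racemic)
Conditions: TMSCl, imidazole, CH2Cl2, 0 °C to rt
Reagents that add atoms: chlorotrimethylsilane, C[Si](C)(C)Cl
Why: Silylation of the tertiary alcohol; the small trimethylsilyl group goes onto hindered carbinols under imidazole catalysis. It leaves only one alkoxide in the next step, which guards against anion-accelerated electrocyclic opening of the four-membered ring, and it is lost in the acid of step 4.

Step 4
Reactants: 7 3-isopropoxy-4-(4-methoxybenzyl)-4-(trimethylsilyloxy)cyclobut-2-en-1-one; 8 4-bromoanisole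
Product: 11 4-hydroxy-4-(4-methoxybenzyl)-3-(4-methoxyphenyl)cyclobut-2-en-1-one (racemic), via 4-methoxyphenyllithium 9 (not isolated), via tertiary cyclobutenol adduct 10 (not isolated)
Conditions: n-BuLi, THF, −78 °C (8 to 9); 7, THF, −78 °C; then 1 M HCl, THF, 0 °C to rt
Reagents that add atoms: water, O
Why: Bromine–lithium exchange gives 9, which adds 1,2 to the only carbonyl left in 7. Dilute acid ionises the doubly activated carbinol of 10, water enters at the isopropoxy carbon and isopropanol leaves (Stork–Danheiser-type 1,3-carbonyl transposition), while the silyl ether is hydrolysed. Direct addition–elimination at the isopropoxy carbon would give the same constitution, so aryl can only end up next to the carbinol carbon; the stereocentre made in 10 is destroyed and 11 is racemic.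

Step 5
Reactants: 11 4-hydroxy-4-(4-methoxybenzyl)-3-(4-methoxyphenyl)cyclobut-2-en-1-one
Product: 12 5-acetoxy-5-(4-methoxybenzyl)-4-(4-methoxyphenyl)furan-2(5H)-one (racemic)
Conditions: Pb(OAc)4 (1.5 equiv), toluene, rt, dark
Reagents that add atoms: lead tetraacetate, CC(=O)O[Pb](OC(C)=O)(OC(C)=O)OC(C)=O
Why: Ligand exchange gives a tetravalent lead alkoxide of the tertiary cyclobutenol; homolysis to the alkoxy radical is followed by β-scission of the strained ring bond between the carbinol carbon and the carbonyl carbon (C2–C5), which turns the carbinol into the C5 ketone and leaves an acyl radical at C2 conjugated with the C3=C4 double bond. The acyl carbon recloses on the ketone oxygen in a 5-endo-trig mode, so the former hydroxyl oxygen becomes O1, and the resulting oxygen-substituted allylic radical at C5 is oxidised by lead to the acyloxy-stabilised cation and captured by acetate. A polar variant, lead-mediated cleavage of an α-hydroxy ketone with the new ketone oxygen trapping the acylium carbon, leads to the same product. The closest known reaction type is this same lead tetraacetate ring expansion of 4-hydroxycyclobut-2-enones to 5-acetoxy-2(5H)-furanones. C5 is the only new stereocentre; nothing controls it and nothing needs to, since it becomes sp2 in step 6. The selectivity required is scission of the ring bond rather than expulsion of the 4-methoxybenzyl radical; release of four-ring strain together with formation of a conjugated acyl radical (or acylium ion) should secure it. The anisyl rings carry no free phenol and are expected to survive the oxidant in a non-acidic medium at room temperature.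

Step 6
Reactants: 12 5-acetoxy-5-(4-methoxybenzyl)-4-(4-methoxyphenyl)furan-2(5H)-one
Product: 13 (Z)-5-(4-methoxybenzylidene)-4-(4-methoxyphenyl)furan-2(5H)-one
Conditions: DBU, CH2Cl2, 0 °C to rt
Reagents that add atoms: none
Why: Base-induced 1,2-elimination of acetic acid across C5–C6 (E2, or E1 after ionisation of the acylal acetate); C6 carries the only β-hydrogens, so the double bond can only form exocyclic. The Z isomer is expected because in the E isomer the benzylidene aryl would clash with the C4 aryl, whereas in the Z isomer it lies beside the ring oxygen; this is the usual outcome for 4-aryl-5-benzylidene butenolides.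

Step 7
Reactants: 13 (Z)-5-(4-methoxybenzylidene)-4-(4-methoxyphenyl)furan-2(5H)-one
Product: 14 (Z)-5-(4-hydroxybenzylidene)-4-(4-hydroxyphenyl)furan-2(5H)-one (rubrolide E)
Conditions: BBr3, CH2Cl2, −78 °C to rt; then H2O
Reagents that add atoms: none
Why: Lewis acid–base complexation of each aryl methyl ether with BBr3 followed by bromide attack at methyl (SN2), then hydrolysis of the aryl borates. The lactone, the enol-ester double bond and its Z geometry should be inert to the reagent at these temperatures, as is usual for methyl-protected arylbutenolides.

Step 8
Reactants: 14 (Z)-5-(4-hydroxybenzylidene)-4-(4-hydroxyphenyl)furan-2(5H)-one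
Product: 15 (Z)-5-(3,5-dibromo-4-hydroxybenzylidene)-4-(3,5-dibromo-4-hydroxyphenyl)furan-2(5H)-one (rubrolide A)
Conditions: Br2 (4.1 equiv), KBr, dioxane–H2O, 0 °C to rt
Reagents that add atoms: bromine, BrBr
Why: Electrophilic aromatic substitution: each free phenol directs bromine to its two ortho positions (para is blocked) and is far more nucleophilic than C3 of the acceptor-substituted ring double bond or the enol-ester double bond, so four equivalents should stop at the tetrabromide. Late ring bromination of phenolic butenolides of this type is an established reaction type.

## Compound list

1 | diisopropyl squarate (3,4-diisopropoxycyclobut-3-ene-1,2-dione) | CC(C)OC1=C(OC(C)C)C(=O)C1=O | starting material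
2 | 4-hydroxy-2,3-diisopropoxycyclobut-2-en-1-one (racemic) | O=C1C(OC(C)C)=C(OC(C)C)C1O | intermediate
3 | 3-isopropoxycyclobut-3-ene-1,2-dione | CC(C)OC1=CC(=O)C1=O | intermediate
4 | 4-methoxybenzyl chloride | COc1ccc(CCl)cc1 | starting material
5 | 4-methoxybenzylmagnesium chloride | COc1ccc(C[Mg]Cl)cc1 | intermediate
6 | 4-hydroxy-3-isopropoxy-4-(4-methoxybenzyl)cyclobut-2-en-1-one (racemic) | O=C1C=C(OC(C)C)C1(O)Cc1ccc(OC)cc1 | intermediate
7 | 3-isopropoxy-4-(4-methoxybenzyl)-4-(trimethylsilyloxy)cyclobut-2-en-1-one (racemic) | O=C1C=C(OC(C)C)C1(O[Si](C)(C)C)Cc1ccc(OC)cc1 | intermediate
8 | 4-bromoanisole | COc1ccc(Br)cc1 | starting material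
9 | 4-methoxyphenyllithium | [Li]c1ccc(OC)cc1 | intermediate
10 | 3-isopropoxy-4-(4-methoxybenzyl)-1-(4-methoxyphenyl)-4-(trimethylsilyloxy)cyclobut-2-en-1-ol (mixture of diastereomers, formed as its lithium alkoxide) | OC1(c2ccc(OC)cc2)C=C(OC(C)C)C1(O[Si](C)(C)C)Cc1ccc(OC)cc1 | intermediate
11 | 4-hydroxy-4-(4-methoxybenzyl)-3-(4-methoxyphenyl)cyclobut-2-en-1-one (racemic) | O=C1C=C(c2ccc(OC)cc2)C1(O)Cc1ccc(OC)cc1 | intermediate
12 | 5-acetoxy-5-(4-methoxybenzyl)-4-(4-methoxyphenyl)furan-2(5H)-one (racemic) | CC(=O)OC1(Cc2ccc(OC)cc2)OC(=O)C=C1c1ccc(OC)cc1 | intermediate
13 | (Z)-5-(4-methoxybenzylidene)-4-(4-methoxyphenyl)furan-2(5H)-one | O=C1C=C(c2ccc(OC)cc2)/C(=C/c2ccc(OC)cc2)O1 | intermediate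
14 | (Z)-5-(4-hydroxybenzylidene)-4-(4-hydroxyphenyl)furan-2(5H)-one (rubrolide E) | O=C1C=C(c2ccc(O)cc2)/C(=C/c2ccc(O)cc2)O1 | intermediate
15 | (Z)-5-(3,5-dibromo-4-hydroxybenzylidene)-4-(3,5-dibromo-4-hydroxyphenyl)furan-2(5H)-one (rubrolide A) | O=C1C=C(c2cc(Br)c(O)c(Br)c2)/C(=C/c2cc(Br)c(O)c(Br)c2)O1 | target

## Step count and least certain steps

Total step count: 8. Longest linear sequence: 8 steps, from 1 to 15; the reagents 5 and 9 are made in the flask from 4 and 8.

**Step 5 (key step).** The alkoxy radical may fragment on the exocyclic side, expelling the stabilised 4-methoxybenzyl radical instead of opening the ring, or the oxidant may attack the electron-rich anisyl rings and benzylic positions.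

The fallback keeps the same skeletal change but makes it without an oxidant and adjusts the oxidation level afterwards. It sets out from 11 and comes back at 13.
- Heating 11 in toluene or p-xylene should open the ring electrocyclically to (E)-4-hydroxy-3,5-bis(4-methoxyphenyl)penta-1,3-dien-1-one F1.
- The hydroxyl of F1 closes onto the ketene carbon to give 5-(4-methoxybenzyl)-4-(4-methoxyphenyl)furan-2(5H)-one F2. This is the known thermal rearrangement of 4-alkyl-4-hydroxycyclobutenones to butenolides.
- F2 is converted with TBSOTf and Et3N into tert-butyl{[5-(4-methoxybenzyl)-4-(4-methoxyphenyl)furan-2-yl]oxy}dimethylsilane F3.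
- F3 is brominated at C5 with NBS at −78 °C to give 5-bromo-5-(4-methoxybenzyl)-4-(4-methoxyphenyl)furan-2(5H)-one F4.
- F4 loses hydrogen bromide with DBU to give 13.

**Step 4.** The cyclobutenyl alkoxide may undergo anion-accelerated electrocyclic ring opening before the acid quench, or the ring may be cleaved during the acid-induced transposition.

The fallback reaches 11 without any alkoxy-substituted cyclobutenyl alkoxide. It sets out from 4 (as its Grignard reagent 5) and comes back at 11.
- 4-Ethynylanisole F5 is combined with dichloroketene F7, generated from trichloroacetyl chloride F6 with Zn–Cu couple in Et2O/DME, in a [2+2] cycloaddition. This gives 4,4-dichloro-3-(4-methoxyphenyl)cyclobut-2-en-1-one F8.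
- Hydrolysis of the geminal dichloride in conc. H2SO4 at 50–60 °C gives 3-(4-methoxyphenyl)cyclobut-3-ene-1,2-dione F9. The O-protonated enone is a cyclobutenyl cation, which should shield the anisyl ring from sulfonation.
- 5 is added at −78 °C. It should attack the carbonyl next to the aryl-bearing carbon, because the other carbonyl is deactivated by vinylogous donation from the anisyl group. This gives 11.

This sequence is one step shorter, but its regiochemistry rests on an aryl donor instead of an alkoxy group, so a regioisomeric adduct may have to be separated.

**Step 6.** Acyl transfer from the acetate to the amidine or to adventitious hydroxide may compete with elimination, giving deacetylation and opening to the γ-keto acid. Control of the double-bond geometry may also be incomplete.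

The fallback changes the elimination from a base-induced to a Lewis-acid-induced ionisation and merges it with the ether cleavage. It sets out from 12 and comes back at 14. Treating 12 directly with BBr3 in CH2Cl2 should ionise the acylal acetate to the acyloxy-stabilised furanyl cation. Loss of a C6 proton gives the Z ylidene under thermodynamic control, and the same reagent then cleaves both methyl ethers. No new isolated compound is involved.

## Further compounds

F1 | step 5 | (E)-4-hydroxy-3,5-bis(4-methoxyphenyl)penta-1,3-dien-1-one | O=C=C/C(c1ccc(OC)cc1)=C(\O)Cc1ccc(OC)cc1
F2 | step 5 | 5-(4-methoxybenzyl)-4-(4-methoxyphenyl)furan-2(5H)-one (racemic) | O=C1C=C(c2ccc(OC)cc2)C(Cc2ccc(OC)cc2)O1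
F3 | step 5 | tert-butyl{[5-(4-methoxybenzyl)-4-(4-methoxyphenyl)furan-2-yl]oxy}dimethylsilane | CC(C)(C)[Si](C)(C)Oc1cc(-c2ccc(OC)cc2)c(Cc2ccc(OC)cc2)o1
F4 | step 5 | 5-bromo-5-(4-methoxybenzyl)-4-(4-methoxyphenyl)furan-2(5H)-one (racemic) | O=C1C=C(c2ccc(OC)cc2)C(Br)(Cc2ccc(OC)cc2)O1
F5 | step 4 | 4-ethynylanisole | C#Cc1ccc(OC)cc1
F6 | step 4 | trichloroacetyl chloride | O=C(Cl)C(Cl)(Cl)Cl
F7 | step 4 | dichloroketene | O=C=C(Cl)Cl
F8 | step 4 | 4,4-dichloro-3-(4-methoxyphenyl)cyclobut-2-en-1-one | O=C1C=C(c2ccc(OC)cc2)C1(Cl)Cl
F9 | step 4 | 3-(4-methoxyphenyl)cyclobut-3-ene-1,2-dione | O=C1C=C(c2ccc(OC)cc2)C1=O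
F0 | step 6 | none | none
A1 | alternative 1 | (Z)-3,5-bis(4-methoxyphenyl)pent-2-en-4-ynoic acid | OC(=O)/C=C(c1ccc(OC)cc1)\C#Cc1ccc(OC)cc1
A2 | alternative 1 | 4-ethynylanisole | C#Cc1ccc(OC)cc1
A3 | alternative 1 | carbon dioxide | O=C=O
A4 | alternative 1 | [(4-methoxyphenyl)ethynyl]zinc chloride | COc1ccc(C#C[Zn]Cl)cc1
A5 | alternative 1 | 3-(4-methoxyphenyl)-1-oxa-2-nickelacyclopent-3-en-5-one (ancillary ligands omitted) | O=C1C=C(c2ccc(OC)cc2)[Ni]O1
A6 | alternative 1 | 4,6-bis(4-methoxyphenyl)-2H-pyran-2-one | O=C1C=C(c2ccc(OC)cc2)C=C(c2ccc(OC)cc2)O1
A7 | alternative 2 | methyl 4-hydroxy-2-(4-methoxybenzyl)-3-(4-methoxyphenyl)-5-oxo-2,5-dihydrofuran-2-carboxylate (racemic; hydroxyl on the carbon next to the lactone carbonyl) | COC(=O)C1(Cc2ccc(OC)cc2)OC(=O)C(O)=C1c1ccc(OC)cc1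
A8 | alternative 2 | methyl 3-(4-methoxyphenyl)-2-oxopropanoate | COC(=O)C(=O)Cc1ccc(OC)cc1
A9 | alternative 3 | (Z)-5-(3,5-dibromo-4-methoxybenzylidene)-4-(3,5-dibromo-4-methoxyphenyl)furan-2(5H)-one | O=C1C=C(c2cc(Br)c(OC)c(Br)c2)/C(=C/c2cc(Br)c(OC)c(Br)c2)O1
A10 | alternative 3 | (Z)-1,3-bis(3,5-dibromo-4-methoxyphenyl)-2-hydroxyprop-2-en-1-one | O=C(c1cc(Br)c(OC)c(Br)c1)/C(O)=C/c1cc(Br)c(OC)c(Br)c1
A11 | alternative 3 | (triphenylphosphoranylidene)ketene | O=C=C=P(c1ccccc1)(c1ccccc1)c1ccccc1
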